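**Retrosynthetic overview** (flavone numbering)

1. The target comes from its 7,4'-dibenzyl ether by hydrogenolysis; the three methyl ethers are in place from the start.
2. The strategy rests on the guaiacol unit of ring A (C5–OH next to C6–OMe) and on C8a–H, the only free position ortho to the C4 acyl carbon. Ring C is cut at O1–C8a, back to an open 1,3-diketone whose ring A still carries hydrogen at C8a.
3. Forward, oxidation of the guaiacol to an ortho-quinone monoketal places C8a beta to the C5 and C4 carbonyls; the diketone enol oxygen closes O1–C8a and loss of methanol restores ring A.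
4. The diketone is cut at C2–C3 (Claisen) into a ring A methyl ketone (from 2,3,4-trihydroxyacetophenone: 4-O-benzylation, 3-O-methylation) and a ring B methyl ester (from 2,5-dimethoxyphenol: benzylation, formylation, oxidative esterification).
5. Ring order: rings A and B are bought as benzenes; ring C, the pyranone, is the only ring made, in the key step.

Key step: step 7

Remark: the target has no stereocenter; the only stereogenic carbon on the way (C8a of intermediate 11) forms as a racemate and is erased in the same flask.

**Route**

Step 1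
Reactants: 1 2,3,4-trihydroxyacetophenone; 2 benzyl bromide (1.0 equiv)
Product: 3 1-[4-(benzyloxy)-2,3-dihydroxyphenyl]ethanone
Conditions: NaHCO3 (1.5 equiv), DMF, 40 °C, under N2
Reagents that add atoms: none
Why: Williamson ether synthesis under weak-base control: the 4-OH, para to the acetyl group and not held in the hydrogen bond to the carbonyl, is the most acidic hydroxyl, so NaHCO3 should form mainly the O4 phenoxide and one equivalent of benzyl bromide should alkylate there.

Step 2
Reactants: 3 1-[4-(benzyloxy)-2,3-dihydroxyphenyl]ethanone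
Product: 4 1-[4-(benzyloxy)-2-hydroxy-3-methoxyphenyl]ethanone
Conditions: MeI (1.1 equiv), K2CO3 (1.1 equiv), acetone, rt
Reagents that add atoms: iodomethane, CI
Why: Williamson methylation: the 2-OH is locked in the six-membered hydrogen bond to the acetyl oxygen and is the less acidic and less nucleophilic of the two hydroxyls, so one equivalent of MeI should methylate O3 only.

Step 3
Reactants: 5 2,5-dimethoxyphenol; 2 benzyl bromide
Product: 6 2-(benzyloxy)-1,4-dimethoxybenzene
Conditions: K2CO3, DMF, rt
Reagents that add atoms: none
Why: Williamson ether synthesis on the only hydroxyl of the molecule.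

Step 4
Reactants: 6 2-(benzyloxy)-1,4-dimethoxybenzene
Product: 7 4-(benzyloxy)-2,5-dimethoxybenzaldehyde
Conditions: POCl3 (1.5 equiv), DMF, 0 to 70 °C; then ice-water
Reagents that add atoms: N,N-dimethylformamide, CN(C)C=O (formyl carbon); water, O (carbonyl oxygen)
Why: Vilsmeier–Haack formylation: the chloroiminium ion attacks the carbon para to the benzyloxy group and ortho to a methoxy group, the only position activated by two donors that does not lie between two substituents, as in the formylation of 1,2,4-trimethoxybenzene to 2,4,5-trimethoxybenzaldehyde.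

Step 5
Reactants: 7 4-(benzyloxy)-2,5-dimethoxybenzaldehyde
Product: 8 methyl 4-(benzyloxy)-2,5-dimethoxybenzoate
Conditions: I2 (1.3 equiv), KOH (2.6 equiv), MeOH/THF, 0 °C
Reagents that add atoms: methanol, CO
Why: Oxidative esterification of an aldehyde with iodine and KOH in methanol: methanol adds to the formyl group and the hemiacetal alkoxide is oxidised by iodine to the methyl ester, while the aryl and benzyl ethers are inert to cold basic methanol.

Step 6
Reactants: 4 1-[4-(benzyloxy)-2-hydroxy-3-methoxyphenyl]ethanone; 8 methyl 4-(benzyloxy)-2,5-dimethoxybenzoate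
Product: 9 1-[4-(benzyloxy)-2-hydroxy-3-methoxyphenyl]-3-[4-(benzyloxy)-2,5-dimethoxyphenyl]propane-1,3-dione
Conditions: LiN(SiMe3)2 (3.5 equiv), THF, −78 °C to rt; then cold aq NH4Cl
Reagents that add atoms: none
Why: Crossed Claisen condensation: LiN(SiMe3)2 turns 4 into its phenoxide-enolate dianion, the enolate carbon is acylated by ester 8 (bond C2–C3) and deprotonation of the product to its diketonate drives the reaction, while the cold, near-neutral quench keeps the 2-hydroxyaryl diketone from cyclodehydrating.

Step 7
Reactants: 9 1-[4-(benzyloxy)-2-hydroxy-3-methoxyphenyl]-3-[4-(benzyloxy)-2,5-dimethoxyphenyl]propane-1,3-dione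
Product: 12 7-(benzyloxy)-2-[4-(benzyloxy)-2,5-dimethoxyphenyl]-5-hydroxy-6-methoxy-4H-chromen-4-one, via ortho-quinone monoketal 10 (not isolated), via dihydrochromenone ketal 11 (not isolated)
Conditions: PhI(OAc)2 (1.1 equiv), MeOH/CH2Cl2 (1:2), −20 °C to rt
Reagents that add atoms: methanol, CO (the two ketal methoxy groups of 10 are equivalent, one comes from the solvent, and either may be the one kept at C6 of 12)
Why: Proposed new method: ligand exchange of the C5 phenol on the trivalent iodine of PhI(OAc)2 and loss of iodobenzene give a phenoxenium-type species that methanol traps at C6, where the resident methoxy group carries the charge, to form monoketal 10; in 10 the C4a=C8a bond is an alkylidene flanked by the C5 and C4 carbonyls, so the enol oxygen of the side-chain diketone adds to C8a to give 11, and ionisation of one ketal methoxy group at C6, helped by the acetic acid set free, followed by proton loss from C8a restores the benzene ring. The closest known reaction types are the PhI(OAc)2/methanol oxidation of 2-methoxyphenols to 6,6-dimethoxycyclohexa-2,4-dienones and the conjugate addition of nucleophiles to such ketals with loss of methanol and rearomatisation; new here is an enol oxygen as the internal nucleophile, so that a pyranone ring is closed by a net C–H to C–O exchange. Ring C closes by 6-endo-trig oxa-Michael addition, O1 onto C8a, with both alkene carbons C4a and C8a inside the new ring. No stereocenter is set: C8a is stereogenic only in 11 and becomes planar again on aromatisation. Three selectivities are needed: methanol capture at C6 and not at C8 (secured by the C6 methoxy donor), oxidation of the phenol before the diketone methylene (secured by low temperature and only a slight excess of oxidant, phenols reacting far faster with PhI(OAc)2 than neutral 1,3-diketones), and closure through the diketone oxygen and not the C5 oxygen (secured because the oxidation turns C5–OH into a ketone and no strong acid or heat is applied before that). The main competitor, attack of solvent methanol at C8a, is countered by the intramolecular six-membered closure and by keeping methanol to a co-solvent share in CH2Cl2.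

Step 8
Reactants: 12 7-(benzyloxy)-2-[4-(benzyloxy)-2,5-dimethoxyphenyl]-5-hydroxy-6-methoxy-4H-chromen-4-one
Product: 13 5,7-dihydroxy-2-(4-hydroxy-2,5-dimethoxyphenyl)-6-methoxy-4H-chromen-4-one (CNP0509606.0)
Conditions: H2 (1 atm), 10% Pd/C, THF/MeOH, rt
Reagents that add atoms: none
Why: Catalytic hydrogenolysis of the two benzyl aryl ethers over zerovalent palladium on carbon; at 1 atm and room temperature the chromone C2=C3 bond, a vinylogous ester conjugated to both aryl rings, and the methyl ethers should stay untouched.

**Compound list**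

1 | 2,3,4-trihydroxyacetophenone | CC(=O)c1ccc(O)c(O)c1O | starting material
2 | benzyl bromide | BrCc1ccccc1 | starting material
3 | 1-[4-(benzyloxy)-2,3-dihydroxyphenyl]ethanone | CC(=O)c1ccc(OCc2ccccc2)c(O)c1O | intermediate
4 | 1-[4-(benzyloxy)-2-hydroxy-3-methoxyphenyl]ethanone | CC(=O)c1ccc(OCc2ccccc2)c(OC)c1O | intermediate
5 | 2,5-dimethoxyphenol | COc1ccc(OC)c(O)c1 | starting material
6 | 2-(benzyloxy)-1,4-dimethoxybenzene | COc1ccc(OC)c(OCc2ccccc2)c1 | intermediate
7 | 4-(benzyloxy)-2,5-dimethoxybenzaldehyde | COc1cc(OCc2ccccc2)c(OC)cc1C=O | intermediate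
8 | methyl 4-(benzyloxy)-2,5-dimethoxybenzoate | COC(=O)c1cc(OC)c(OCc2ccccc2)cc1OC | intermediate
9 | 1-[4-(benzyloxy)-2-hydroxy-3-methoxyphenyl]-3-[4-(benzyloxy)-2,5-dimethoxyphenyl]propane-1,3-dione | COc1c(O)c(C(=O)CC(=O)c2cc(OC)c(OCc3ccccc3)cc2OC)ccc1OCc1ccccc1 | intermediate
10 | 1-[4-(benzyloxy)-5,5-dimethoxy-6-oxocyclohexa-1,3-dien-1-yl]-3-[4-(benzyloxy)-2,5-dimethoxyphenyl]propane-1,3-dione (ortho-quinone monoketal, not isolated) | COC1(OC)C(=O)C(C(=O)CC(=O)c2cc(OC)c(OCc3ccccc3)cc2OC)=CC=C1OCc1ccccc1 | intermediate
11 | 7-(benzyloxy)-2-[4-(benzyloxy)-2,5-dimethoxyphenyl]-5-hydroxy-6,6-dimethoxy-6,8a-dihydro-4H-chromen-4-one (racemic at C8a, not isolated) | COC1(OC)C(OCc2ccccc2)=CC2OC(c3cc(OC)c(OCc4ccccc4)cc3OC)=CC(=O)C2=C1O | intermediate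
12 | 7-(benzyloxy)-2-[4-(benzyloxy)-2,5-dimethoxyphenyl]-5-hydroxy-6-methoxy-4H-chromen-4-one | COc1cc(-c2cc(=O)c3c(O)c(OC)c(OCc4ccccc4)cc3o2)c(OC)cc1OCc1ccccc1 | intermediate
13 | 5,7-dihydroxy-2-(4-hydroxy-2,5-dimethoxyphenyl)-6-methoxy-4H-chromen-4-one | COc1cc(-c2cc(=O)c3c(O)c(OC)c(O)cc3o2)c(OC)cc1O | target

**Step count**

Total step count: 8.
Longest linear sequence: 6 steps (5 → 6 → 7 → 8 → 9 → 12 → 13; steps 3 to 8).

**Steps most likely to fail**

Step 7 (the step that bears the label "Proposed new method:").
- What may go wrong: oxidation at the diketone methylene in place of the phenol; capture of monoketal 10 at C8a by solvent methanol in place of the enol oxygen; Diels–Alder dimerisation of 10; failure of the enol to reach the rotamer in which O1 faces C8a.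
- Fallback with known chemistry only: the oxygen at C8a is carried in from the start and ring C is closed by classical cyclodehydration. It sets out from ester 8 and comes back to the route at target 13.
- Purchased 1-[2,4-bis(benzyloxy)-6-hydroxyphenyl]ethanone (CC(=O)c1c(O)cc(OCc2ccccc2)cc1OCc1ccccc1) is oxidised para to its phenol by the Elbs persulfate reaction (K2S2O8, aq NaOH/pyridine) to potassium 3-acetyl-2,6-bis(benzyloxy)-4-hydroxyphenyl sulfate F1. Dilute HCl hydrolyses this to 1-[2,4-bis(benzyloxy)-3,6-dihydroxyphenyl]ethanone F2.
- MeI/K2CO3 in acetone methylates the hydroxyl that is not hydrogen-bonded to the carbonyl and should give 1-[2,4-bis(benzyloxy)-6-hydroxy-3-methoxyphenyl]ethanone F3.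
- Claisen condensation of this ketone with 8 (LiN(SiMe3)2, THF) should give 1-[2,4-bis(benzyloxy)-6-hydroxy-3-methoxyphenyl]-3-[4-(benzyloxy)-2,5-dimethoxyphenyl]propane-1,3-dione F4. Only one phenol is free in it, so cyclodehydration (TsOH cat., toluene, 80 °C) can give only 5,7-bis(benzyloxy)-2-[4-(benzyloxy)-2,5-dimethoxyphenyl]-6-methoxy-4H-chromen-4-one F5.
- Hydrogenolysis of its three benzyl ethers (H2, 10% Pd/C) gives 13.

Step 6.
- What may go wrong: acylation at the phenoxide oxygen in place of the enolate carbon; stalling of the condensation with the electron-rich, ortho-substituted ester; cyclodehydration through the C2 hydroxyl during work-up.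
- Fallback: acyl transfer inside the molecule (Baker–Venkataraman rearrangement) in place of the intermolecular condensation. It sets out from aldehyde 7 and ketone 4 and comes back at diketone 9.
- Pinnick oxidation of 7 (NaClO2, NaH2PO4, 2-methyl-2-butene, t-BuOH/H2O) should give 4-(benzyloxy)-2,5-dimethoxybenzoic acid F6.
- Steglich esterification with the phenol of 4 (EDC·HCl, DMAP, CH2Cl2) should give 6-acetyl-3-(benzyloxy)-2-methoxyphenyl 4-(benzyloxy)-2,5-dimethoxybenzoate F7.
- KOH in pyridine at 50 °C moves the aroyl group from oxygen to the enolate carbon through a six-membered transition state; cold dilute acetic acid then liberates 9.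

Step 1.
- What may go wrong: alkylation spread over O3 and O4, double benzylation, and air oxidation of the pyrogallol unit under base.
- Fallback: the ring A ketone is built from a symmetric phenol, so that three hydroxyls need not be told apart. It sets out from benzyl bromide 2 and purchased 2-methoxyresorcinol (COc1c(O)cccc1O) and comes back at ketone 4.
- Acetylation with acetic acid in BF3·OEt2 at 90 °C can occur only at the two equivalent positions ortho to a hydroxyl and should give 1-(2,4-dihydroxy-3-methoxyphenyl)ethanone F8.
- Benzyl bromide 2 with K2CO3 in refluxing acetone alkylates the 4-OH, which is not hydrogen-bonded to the carbonyl, to give 4.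

Further compounds
F1 | step 7 | potassium 3-acetyl-2,6-bis(benzyloxy)-4-hydroxyphenyl sulfate | CC(=O)c1c(O)cc(OCc2ccccc2)c(OS(=O)(=O)[O-])c1OCc1ccccc1.[K+]
F2 | step 7 | 1-[2,4-bis(benzyloxy)-3,6-dihydroxyphenyl]ethanone | CC(=O)c1c(O)cc(OCc2ccccc2)c(O)c1OCc1ccccc1
F3 | step 7 | 1-[2,4-bis(benzyloxy)-6-hydroxy-3-methoxyphenyl]ethanone | CC(=O)c1c(O)cc(OCc2ccccc2)c(OC)c1OCc1ccccc1
F4 | step 7 | 1-[2,4-bis(benzyloxy)-6-hydroxy-3-methoxyphenyl]-3-[4-(benzyloxy)-2,5-dimethoxyphenyl]propane-1,3-dione | COc1c(OCc2ccccc2)cc(O)c(C(=O)CC(=O)c2cc(OC)c(OCc3ccccc3)cc2OC)c1OCc1ccccc1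
F5 | step 7 | 5,7-bis(benzyloxy)-2-[4-(benzyloxy)-2,5-dimethoxyphenyl]-6-methoxy-4H-chromen-4-one | COc1cc(-c2cc(=O)c3c(OCc4ccccc4)c(OC)c(OCc4ccccc4)cc3o2)c(OC)cc1OCc1ccccc1
F6 | step 6 | 4-(benzyloxy)-2,5-dimethoxybenzoic acid | COc1cc(OCc2ccccc2)c(OC)cc1C(=O)O
F7 | step 6 | 6-acetyl-3-(benzyloxy)-2-methoxyphenyl 4-(benzyloxy)-2,5-dimethoxybenzoate | CC(=O)c1ccc(OCc2ccccc2)c(OC)c1OC(=O)c1cc(OC)c(OCc2ccccc2)cc1OC
F8 | step 1 | 1-(2,4-dihydroxy-3-methoxyphenyl)ethanone | CC(=O)c1ccc(O)c(OC)c1O
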